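If both ways out of G run first order in G, as the way to X through Z and the way to Q unaided do, then the split between them at any moment does not depend on how much G stands there, and the concentration to find is that of Z. The way to X is then pseudo-first-order in G, and the catalyst starts as D, which turns into Z.

G 0.80 M; D 0.058 mol%; time 12 min

1. why nothing more happens at 12 min, or that something still does (no working catalyst is left / all of G has reacted / it is still moving)
2. how much of the G has reacted by 12 min
3. how much X there is at 12 min, in percent of the G charged
4. how much Q there is at 12 min, in percent of the G charged

- percent here means G units held: one G.X counts as two
- what is said of X includes E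
- E is a solid; its amount is given per volume of the solution
- the reaction counts as stopped when no species that holds the G changes by six tenths of a point or more over the second half of the time
- run time (flask): 12 min

I ranked the times, fastest first. Crystals exchanged with the solution in about 0.338 s, far quicker than the 0.22 min half-life of G on its way to Q, so I took dissolved X as held near 22 mM once crystals had formed. D turned into Z with a half-life of 0.44 min, slower than that loss of G, so G was disappearing while the catalyst was still appearing. Step 4 took dissolved X with a half-life of 0.55 min at G as charged, longer than the half-life of G, so I left it out of my sum. The run of 12 min was far longer than any of these half-lives, and I reckoned G reacted to 100 %.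

The catalyst charged came to 0.464 mM. Even fully formed it would pull on G at 0.0180 /s, less than the 0.0523 /s of the unaided way, so I let that unaided way set the life of G and averaged Z over it:

Z averaged = 0.464 mM × 0.0263 /s / (0.0523 /s + 0.0263 /s) = 0.155 mM

This is the mean working catalyst, the concentration of Z averaged over the life of G. The split followed:

X = 38.7 /M/s × 0.155 mM / (0.0523 /s + 38.7 /M/s × 0.155 mM) = 10.3 %

Q = 89.7 %

The forecast said that all of G has reacted, with 100 % reacted, 8.6 % of X and 90 % of Q, on the grounds that “G is gone within a couple of minutes and most of it ends up as Q”. Its X stood below mine.

The simulation showed that all of G has reacted, with 100 % reacted, 8.72 % of X and 90.1 % of Q.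

    G + Z → Z + X (k1 = 38.7 /M/s)
    G → Q (k2 = 0.0523 /s)
    E ⇌ X, rate k3*(cs3 - [X]) while solid is left; crystals form when [X] > cs3 (cs3 = 22 mM, k3 = 2.96 /s)
    G + X → G.X (k4 = 0.0264 /M/s)
    D → Z (k5 = 0.0263 /s)

In this flask the mean working catalyst of 0.155 mM had given me a share of X of 10.3 %, against the 8.72 % found. The neighbouring flask held 1.4 M of G at the same loading, so its mean working catalyst came to 0.272 mM, and the same split gave 16.8 % of X. That neighbouring flask ended with 0 % of its G left, 84.8 % of Q and 13.7 % of X.

Its constants stand for no real mixture; no experiment stands behind them.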